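**Remark on the chemistry:** locants are the germacrane locants of the target throughout (C1 ketone, C2=C3 furanone alkene, C4=C5, C6 lactone carbinol, C7, C8 ester carbinol, C9 carbinol, C10 quaternary, C11–C13 methylene-lactone carbons, C14 methyl on C10, C15 methyl on C4). In the six-membered intermediates β is the ring face that carries the three-carbon branch on C7, α the other face.

## Analysis of the target

The target is a ten-membered carbocycle (C1–C10) bridged by an oxygen between C3 and C10, which makes a 3(2H)-furanone (O, C3, C2, C1, C10). A γ-lactone with an exocyclic methylene is fused at C6–C7 (C6–O–C12(=O)–C11(=C13)–C7). The ring carries a Z-C4=C5 alkene, a methacrylate on O8 and a free hydroxyl on C9. Five contiguous stereocentres run from C6 to C10 (6S,7S,8S,9S,10R): the lactone is cis-fused (H6 and H7 on the same side), O8 and O9 are cis to each other and to the C11 branch on C7, and the C10 oxygen is trans to O9. Sensitive groups are the two Michael acceptors (methylene lactone, methacrylate), the vinylogous ester of the furanone, the allylic lactone C6–O bond, and the O8/O9 pair, across which an acyl group can migrate. The difficulties are the bridged medium ring, four contiguous oxygenated carbons (C8, C9, C10, C1), the cis ring fusion of the lactone, and telling O8 from O9. The strategy rests on one feature: C6, C7, C8, C9, C10 and C1, with the C14 methyl and the C11–C13 branch para to each other, are the ring of carvone, so the ten-membered ring is a carvone ring with C2–C5 inserted into the C1–C6 bond.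

## Retrosynthetic reasoning

**C8 ester.** The methacrylate is cut first, back to diol 27, because no acrylate survives the organometallic and basic steps. The forward acylation must pick the C8 hydroxyl, flanked by a methine, over the C9 hydroxyl, which is neopentyl next to quaternary C10.

**Furanone C10–O–C3 bond.** 27 is opened to the acyclic vinylogous ethyl ester 25, with C10–O as an acetal ether and O8/O9 as an acetonide. One acid treatment then unmasks three hydroxyls to give triol 26 and lets the C10 hydroxyl replace ethoxide at C3. C3 already has the right oxidation level, so no late oxidation of the ring is needed.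

**C4=C5 alkene.** 25 is traced to the C5 alcohol 23. C4–H is the γ-hydrogen of the vinylogous ester, so elimination through the dienolate is not stereospecific and the ring should choose the Z-alkene; the C4 stereocentre is thereby irrelevant.

**Lactone C6–O bond.** The lactone oxygen is put on C6 by opening a C5–C6 epoxide with the C12 carboxylate, so 23 comes from epoxy acid 22 and this from acid 21. The cut is made here because the exposed face of the C5=C6 alkene is the face that carries C11 and C15. An oxygen delivered from that face has the wrong configuration at C6 for a cis-fused lactone, and backside attack by the carboxylate inverts it. The same step leaves the C5 oxygen that is eliminated afterwards.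

**C12 oxidation level.** Acid 21 comes from silyl ether 18 by desilylation to 19 and oxidation. Raising C12 to the acid before the epoxidation also turns the side-chain alkene into an acrylate, inert to the electrophilic oxidant.

**Key disconnection, C3–C4 with cleavage of C1–C6.** 18 is the [3,3] product of carbinol 16, a cyclohexanol with an ethoxyethynyl group on C1 and an (E)-propenyl group on C6. The ring is thus made by a four-carbon ring expansion instead of an end-to-end closure, and the alkyne arrives with the C3 oxygen in place. The stereocentres C7–C10 are set beforehand on a chair.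

**C1–C2 bond.** 16 comes from ketone 14 and ethoxyacetylene 15. The chair of 14 has the C14 methyl axial on the β face, so the acetylide must enter from the α face and ends up cis to the propenyl group. This cis arrangement leads to the Z-C5=C6 alkene in 18, and the later steps are planned for it.

**C6–C5 bond.** 14 comes from ketone 12 and (E)-1-bromopropene 13 by α-alkenylation. C10 is quaternary, so C6 is the only enolisable position.

**C10 and C1 oxygens.** Ketone 12 goes back through ketol 11 to the cis-diol 8, made by syn-dihydroxylation of cyclohexene 7 from the face opposite the acetonide. Epoxide opening was not used, because the C10 oxygen needed is equatorial and diaxial opening gives its epimer. The C7 branch is carried as a 2-methyloxirane from 4 to 8, since OsO4 would otherwise attack the isopropenyl group first. The oxirane is then isomerised to the allylic alcohol 9, which supplies the C12 oxygen, and protected as 10.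

**C8 and C9 oxygens.** 7 comes from (S)-carvone 1. The carvone carbonyl becomes C9, its α′-methylene C8 and its enone alkene C10=C1, so all four oxygenated carbons are reachable by enolate, carbonyl or alkene chemistry; this mapping requires the (S)-enantiomer. Enolate hydroxylation gives the 8α-alcohol 2, trans to the branch, Mitsunobu inversion gives 3, and 1,2-reduction anti to the axial ester gives the all-cis pattern in 6 by way of 4 and 5.

## Alternatives that were turned down

**Alternative 1:** The cut is at C8=C9, followed by syn-dihydroxylation. In the forward step the second-generation Hoveyda–Grubbs catalyst would join a vinyl group on C7 with one on C10 and release ethylene, giving the Z-8,9-alkene core A1. For it: the route is convergent, the furanone and lactone are made on small fragments, and one dihydroxylation gives the cis O8/O9 pair. Against it: the vinyl group on C10 is neopentyl and next to an ether oxygen, the closure has to form a bridged ten-membered ring against strain, and A1 contains a methylene lactone and a trisubstituted diene that can enter metathesis. The two oxygens must then be added to one face of a flexible ring, and O8 still has to be told from O9. Both fragments also need their stereocentres (C6, C7, C10) made from nothing. On convergence it is stronger than the chosen plan. The chosen plan offers ring formation without an entropic penalty and C7–C10 set on a chair from a terpene.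

**Alternative 2:** The cuts are C2–C3 and C4–C5, made by a [2+2] photocycloaddition, followed by electrocyclic opening of the cyclobutene. In the forward step irradiation near 350 nm would add a 1-propynyl ether on the C10 oxygen across the enone alkene of an eight-membered ring, closing the oxolanone and a fused cyclobutene to give the tricyclic photoadduct A2. For it: the furanone ring and the C3 oxygen are made in one step, and conrotatory opening of A2 would deliver the E,Z-diene that the target has, which is better control of C4=C5 than an elimination gives. Against it: an alkynyl ether of a tertiary alcohol is hard to make and keep, eight-membered cyclic enones isomerise about the double bond on irradiation, and the eight-membered substrate must already carry C6–C10 with full control, for which no terpene ring is at hand. The chosen plan is weaker on diene geometry but starts from a ring whose stereocontrol is predictable.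

**Alternative 3:** The cuts are C7–C11 and C8–O on a finished ten-membered core. In the forward step Bu3SnH with excess nitroxide would turn a bromoallyl acetal on O6 into a vinyl radical that closes 5-exo on C7, and the C8 radical would be caught by the nitroxide, giving the cis-fused methylene lactol ether A3. For it: a 5-exo closure from O6 gives the cis ring fusion by itself, and C8 is oxygenated in the same step; on the lactone fusion it is stronger than the chosen plan, which needs an inversion. Against it: nitroxides intercept stannyl and vinyl radicals before cyclisation, the conjugated furanone–diene competes as a radical acceptor, and the configuration at C8 in A3 is left to the trap. Most of all, the bridged ring with a C7=C8 alkene, C9–OH and C10 must come from an unspecified macrocyclisation, so the main problem is only moved. The chosen plan solves ring and stereocentres C7–C10 together and pays with two more steps at the lactone.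

Key step: step 13

## Route

**Step 1**
Reactants: 1 (S)-(+)-carvone
Product: 2 (5R,6R)-6-hydroxycarvone (8α-hydroxyl trans to the isopropenyl group)
Conditions: KN(SiMe3)2, THF, −78 °C; trans-2-(phenylsulfonyl)-3-phenyloxaziridine, −78 °C; aq NH4Cl
Reagents that add atoms: trans-2-(phenylsulfonyl)-3-phenyloxaziridine, O=S(=O)(N1OC1c1ccccc1)c1ccccc1
Why: Kinetic deprotonation of the enone at the α′-methylene (C8) and enolate hydroxylation by the oxaziridine; the oxidant should approach anti to the neighbouring isopropenyl group, setting the 8α-alcohol.

**Step 2**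
Reactants: 2 (5R,6R)-6-hydroxycarvone
Product: 3 (1S,6R)-3-methyl-2-oxo-6-(prop-1-en-2-yl)cyclohex-3-en-1-yl 4-nitrobenzoate (8β-ester)
Conditions: 4-O2NC6H4CO2H, PPh3, DIAD, THF, 0 °C to rt
Reagents that add atoms: 4-nitrobenzoic acid, O=C(O)c1ccc(cc1)[N+](=O)[O-]
Why: Mitsunobu reaction; SN2 displacement of the oxyphosphonium group inverts C8 and places the oxygen cis to the C7 branch, as in the inversion of an equatorial cyclohexanol flanked by a branched carbon.

**Step 3**
Reactants: 3 the 8β-(4-nitrobenzoate)
Product: 4 the 11,12-epoxide of 3 (2-methyloxiran-2-yl group on C7; both epimers at C11)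
Conditions: mCPBA, CH2Cl2, 0 °C
Reagents that add atoms: mCPBA, O=C(OO)c1cccc(Cl)c1
Why: Prilezhaev epoxidation; the peracid takes the electron-rich isopropenyl alkene and leaves the enone alkene. The oxirane masks this alkene for step 6 and carries the future C12 oxygen; its configuration is lost in step 7.

**Step 4**
Reactants: 4 the epoxy enone ester
Product: 6 the 8β,9β-diol (cyclohex-1(10)-ene with the oxirane on C7), via hydroxy ester 5 (not isolated)
Conditions: NaBH4, CeCl3·7H2O, MeOH, −78 °C; then K2CO3 (cat.), 0 °C
Reagents that add atoms: none
Why: Luche 1,2-reduction; hydride should add from the α face, anti to the axial C8–O bond, giving the 9β-alcohol as in the reduction of carvone to cis-carveol. Methanolysis then frees the cis-diol.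

**Step 5**
Reactants: 6 the 8β,9β-diol
Product: 7 the 8,9-O-isopropylidene derivative of 6
Conditions: 2-methoxypropene, PPTS (cat.), CH2Cl2, 0 °C
Reagents that add atoms: 2-methoxypropene, C=C(C)OC
Why: Acetal formation on a cis-1,2-diol; the short, cold treatment with a weak acid is chosen to spare the oxirane.

**Step 6**
Reactants: 7 the acetonide
Product: 8 the 1α,10α-diol of 7 (C14 methyl β)
Conditions: OsO4 (cat.), N-methylmorpholine N-oxide, acetone/H2O, rt
Reagents that add atoms: N-methylmorpholine N-oxide, C[N+]1([O-])CCOCC1; water, O
Why: Upjohn syn-dihydroxylation of the only alkene present; OsO4 should add from the α face, anti to the allylic oxygen on C9 and to the acetonide, which sets the C10 oxygen α and trans to O9.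

**Step 7**
Reactants: 8 the epoxy diol
Product: 9 the 1α,10α,12-triol with the C11=C13 alkene restored (3-hydroxyprop-1-en-2-yl group on C7)
Conditions: Et2AlCl, lithium 2,2,6,6-tetramethylpiperidide (from the amine and n-BuLi), toluene, 0 °C; H2O work-up
Reagents that add atoms: none
Why: Base-induced isomerisation of a 2,2-disubstituted oxirane to the allylic alcohol by Et2Al(2,2,6,6-tetramethylpiperidide), used in excess because the two free hydroxyls consume base; the proton is taken from the methyl group, not from the hindered ring methine, and both C11 epimers converge.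

**Step 8**
Reactants: 9 the triol
Product: 10 the 12-O-tert-butyldimethylsilyl ether of 9
Conditions: TBSCl, imidazole, CH2Cl2, 0 °C
Reagents that add atoms: tert-butyldimethylsilyl chloride, CC(C)(C)[Si](C)(C)Cl
Why: Silylation of the primary allylic hydroxyl in preference to the axial secondary and the tertiary hydroxyl.

**Step 9**
Reactants: 10 the silyl ether diol
Product: 11 the 10α-hydroxy 1-ketone
Conditions: IBX, DMSO, rt
Reagents that add atoms: none
Why: IBX oxidises the secondary alcohol of a 1,2-diol to the α-ketol without cleaving the C1–C10 bond; the tertiary hydroxyl cannot react.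

**Step 10**
Reactants: 11 the ketol
Product: 12 the 10-O-methoxymethyl ketone
Conditions: MOMCl, i-Pr2NEt, NaI (cat.), 1,2-dichloroethane, 50 °C
Reagents that add atoms: chloromethyl methyl ether, COCCl
Why: Alkylation of the tertiary α-ketol hydroxyl as an acetal ether. An acetal is chosen because a silyl group would migrate to the C1 alkoxide in step 13.

**Step 11**
Reactants: 12 the ketone; 13 (E)-1-bromoprop-1-ene
Product: 14 the 6α-[(E)-prop-1-enyl] ketone
Conditions: Pd2(dba)3 (cat.), P(t-Bu)3 (cat.), LiN(SiMe3)2, toluene, 50 °C; aq NH4Cl
Reagents that add atoms: none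
Why: Palladium-catalysed α-alkenylation of a ketone enolate with retention of the alkene geometry; C6 is the only enolisable carbon. Axial protonation of the product dienolate at C6, or equilibration, should leave the propenyl group equatorial and trans to the C7 branch.

**Step 12**
Reactants: 14 the alkenyl ketone; 15 ethoxyacetylene
Product: 16 the 1α-(ethoxyethynyl) 1β-carbinol (alkynyl cis to the propenyl group)
Conditions: 15, n-BuLi, THF, −78 °C; CeCl3, −78 °C; then 14; aq NH4Cl
Reagents that add atoms: none
Why: 1,2-Addition of the acetylide transmetallated with CeCl3, which suppresses enolisation at C6; the chair of 14 has the C14 methyl axial on the β face, so the nucleophile should enter axially from the α face.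

**Step 13**
Reactants: 16 the alkynyl carbinol
Product: 18 the ring-expanded (2E,5Z)-3-ethoxycyclodeca-2,5-dien-1-one (C15 methyl on C4; 12-O-silyl; acetonide; 10-O-methoxymethyl), via potassium allenolate 17 (not isolated)
Conditions: KH, 18-crown-6, THF, 0 °C to rt; aq NH4Cl, −78 °C
Reagents that add atoms: none
Why: Proposed new method: the potassium alkoxide at C1 weakens the C1–C6 bond and the array C3≡C2–C1–C6–C5=C4 undergoes an anionic oxy-Cope [3,3] shift that forms C3–C4 and cleaves C1–C6, giving allenolate 17, which is protonated at C2 to the vinylogous ester 18. The closest known reaction type is the anionic oxy-Cope ring expansion of 1,2-dialkenylcyclohexanols to cyclodec-5-enones and its all-carbon 1-alkynyl variant; an alkoxyalkyne as the two-carbon partner is not established. The ten-membered ring is closed by four-carbon ring expansion of the six-membered ring, not by joining two chain ends. The axial alkynyl and equatorial propenyl groups are gauche, and C4 can reach C3 only beneath the α face, which places C4 syn to C7 about the C6–C5 bond and should fix the new C5=C6 alkene as Z. C4 is formed as one stereocentre, controlled by the C1 and C6 configurations and the E-geometry of the propenyl group, and is removed in step 17. The step needs the shift to be faster than loss of the acetylide from the alkoxide; strain relief at three contiguous fully substituted carbons, the crown-ether-separated counter-ion and irreversible enolate formation should secure this. The acetal on O10 keeps a second alkoxide and silyl migration out of the reaction.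

**Step 14**
Reactants: 18 the silyl ether
Product: 19 the 12-alcohol
Conditions: Bu4NF, AcOH, THF, 0 °C
Reagents that add atoms: none
Why: Fluoride cleavage of the primary silyl ether; acetic acid buffers the medium so that the acidic C4–H and the vinylogous ester are left alone.

**Step 15**
Reactants: 19 the allylic alcohol
Product: 21 the 12-carboxylic acid (2-substituted acrylic acid on C7), via enal 20 (not isolated)
Conditions: TEMPO (cat.), PhI(OAc)2, MeCN/H2O, rt
Reagents that add atoms: water, O
Why: Oxoammonium oxidation of a primary alcohol through the aldehyde hydrate to the acid; the alkenes, acetals and the vinylogous ester are not touched.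

**Step 16**
Reactants: 21 the acid
Product: 23 the 5-hydroxy 12,6-lactone (cis-fused, 6R), via epoxy acid 22 (not isolated)
Conditions: dimethyldioxirane, acetone, −20 °C; then PPTS (cat.), CH2Cl2, rt
Reagents that add atoms: dimethyldioxirane, CC1(C)OO1
Why: The dioxirane epoxidises the cis-disubstituted C5=C6 alkene (the acrylic acid and the vinylogous ester are electron-poor) on the face that carries C11 and C15, the other face being covered by the ring. The carboxylate then opens the epoxide at C6 in a 5-exo closure with inversion, which gives the cis-fused lactone and leaves the epoxide oxygen on C5.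

**Step 17**
Reactants: 23 the hydroxy lactone
Product: 25 the (2E,4Z)-3-ethoxy dienone 12,6-lactone, via mesylate 24 (not isolated)
Conditions: MsCl, Et3N, CH2Cl2, 0 °C; then DBU, rt
Reagents that add atoms: none
Why: Mesylation and E1cB elimination through the dienolate formed at C4, the γ-position of the vinylogous ester; because C4 becomes planar, its configuration does not matter, and the ring should favour the Z-alkene.

**Step 18**
Reactants: 25 the dienone lactone
Product: 27 the furanone 8,9-diol (target without the methacryloyl group), via triol 26 (not isolated)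
Conditions: CF3CO2H/H2O, 0 °C to rt
Reagents that add atoms: none
Why: Acid hydrolysis of the methoxymethyl ether and the acetonide; the freed C10 hydroxyl then adds to C3 of the protonated vinylogous ester and ethanol is lost, closing the 3(2H)-furanone by addition–elimination.

**Step 19**
Reactants: 27 the diol
Product: 28 the target, (4Z,6S,7S,8S,9S,10R)-9-hydroxy-8-(2-methylprop-2-enoyloxy)-1-oxo-3,10-epoxygermacra-2,4,11(13)-trien-12,6-olide
Conditions: methacrylic anhydride, Et3N, DMAP (cat.), CH2Cl2, −40 °C
Reagents that add atoms: methacrylic anhydride, CC(=C)C(=O)OC(=O)C(C)=C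
Why: Acyl transfer to the less hindered C8 hydroxyl; the C9 hydroxyl is neopentyl next to quaternary C10, and the low temperature and short time limit acyl migration.

## Compound list

1 | (S)-(+)-carvone | CC1=CC[C@@H](CC1=O)C(C)=C | starting material
2 | (5R,6R)-6-hydroxycarvone (8α-ol) | C1=C(C)C(=O)[C@H](O)[C@@H](C(C)=C)C1 | intermediate
3 | (1S,6R)-3-methyl-2-oxo-6-(prop-1-en-2-yl)cyclohex-3-en-1-yl 4-nitrobenzoate | C1=C(C)C(=O)[C@@H](OC(=O)c2ccc(cc2)[N+](=O)[O-])[C@@H](C(C)=C)C1 | intermediate
4 | 11,12-epoxide of 3 (both C11 epimers) | C1=C(C)C(=O)[C@@H](OC(=O)c2ccc(cc2)[N+](=O)[O-])[C@@H](C3(C)CO3)C1 | intermediate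
5 | 9β-hydroxy 8β-(4-nitrobenzoate) | C1=C(C)[C@@H](O)[C@@H](OC(=O)c2ccc(cc2)[N+](=O)[O-])[C@@H](C3(C)CO3)C1 | intermediate
6 | 8β,9β-diol with the oxirane on C7 | C1=C(C)[C@@H](O)[C@@H](O)[C@@H](C2(C)CO2)C1 | intermediate
7 | 8,9-O-isopropylidene derivative of 6 | C1=C(C)[C@H]2OC(C)(C)O[C@H]2[C@@H](C3(C)CO3)C1 | intermediate
8 | 1α,10α-diol of 7 | O[C@@H]1[C@](C)(O)[C@H]2OC(C)(C)O[C@H]2[C@@H](C3(C)CO3)C1 | intermediate
9 | 1α,10α,12-triol with C11=C13 | O[C@@H]1[C@](C)(O)[C@H]2OC(C)(C)O[C@H]2[C@@H](C(=C)CO)C1 | intermediate
10 | 12-O-tert-butyldimethylsilyl ether of 9 | O[C@@H]1[C@](C)(O)[C@H]2OC(C)(C)O[C@H]2[C@@H](C(=C)CO[Si](C)(C)C(C)(C)C)C1 | intermediate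
11 | 10α-hydroxy 1-ketone | O=C1[C@](C)(O)[C@H]2OC(C)(C)O[C@H]2[C@@H](C(=C)CO[Si](C)(C)C(C)(C)C)C1 | intermediate
12 | 10-O-methoxymethyl ketone | O=C1[C@](C)(OCOC)[C@H]2OC(C)(C)O[C@H]2[C@@H](C(=C)CO[Si](C)(C)C(C)(C)C)C1 | intermediate
13 | (E)-1-bromoprop-1-ene | C/C=C/Br | starting material
14 | 6α-[(E)-prop-1-enyl] ketone | O=C1[C@](C)(OCOC)[C@H]2OC(C)(C)O[C@H]2[C@@H](C(=C)CO[Si](C)(C)C(C)(C)C)[C@@H]1/C=C/C | intermediate
15 | ethoxyacetylene | C#COCC | starting material
16 | 1α-(ethoxyethynyl) 1β-carbinol (oxy-Cope precursor) | CCOC#C[C@]1(O)[C@](C)(OCOC)[C@H]2OC(C)(C)O[C@H]2[C@@H](C(=C)CO[Si](C)(C)C(C)(C)C)[C@@H]1/C=C/C | intermediate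
17 | potassium allenolate of the ring-expanded ketone | [K+].[O-]C1=C=C(OCC)[C@H](C)/C=C\[C@H](C(=C)CO[Si](C)(C)C(C)(C)C)[C@@H]2OC(C)(C)O[C@@H]2[C@@]1(C)OCOC | intermediate
18 | (2E,5Z)-3-ethoxycyclodeca-2,5-dien-1-one (12-O-silyl) | O=C1/C=C(OCC)\[C@H](C)/C=C\[C@H](C(=C)CO[Si](C)(C)C(C)(C)C)[C@@H]2OC(C)(C)O[C@@H]2[C@@]1(C)OCOC | intermediate
19 | 12-alcohol of 18 | O=C1/C=C(OCC)\[C@H](C)/C=C\[C@H](C(=C)CO)[C@@H]2OC(C)(C)O[C@@H]2[C@@]1(C)OCOC | intermediate
20 | 12-aldehyde (enal) | O=C1/C=C(OCC)\[C@H](C)/C=C\[C@H](C(=C)C=O)[C@@H]2OC(C)(C)O[C@@H]2[C@@]1(C)OCOC | intermediate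
21 | 12-carboxylic acid | O=C1/C=C(OCC)\[C@H](C)/C=C\[C@H](C(=C)C(=O)O)[C@@H]2OC(C)(C)O[C@@H]2[C@@]1(C)OCOC | intermediate
22 | 5,6-epoxy acid | O=C1/C=C(OCC)\[C@H](C)[C@H]3O[C@H]3[C@H](C(=C)C(=O)O)[C@@H]2OC(C)(C)O[C@@H]2[C@@]1(C)OCOC | intermediate
23 | 5-hydroxy 12,6-lactone (6R) | O=C1/C=C(OCC)\[C@H](C)[C@@H](O)[C@@H]3OC(=O)C(=C)[C@@H]3[C@@H]2OC(C)(C)O[C@@H]2[C@@]1(C)OCOC | intermediate
24 | 5-mesylate of 23 | O=C1/C=C(OCC)\[C@H](C)[C@@H](OS(C)(=O)=O)[C@@H]3OC(=O)C(=C)[C@@H]3[C@@H]2OC(C)(C)O[C@@H]2[C@@]1(C)OCOC | intermediate
25 | (2E,4Z)-3-ethoxy dienone 12,6-lactone | O=C1/C=C(OCC)\C(C)=C/[C@@H]3OC(=O)C(=C)[C@@H]3[C@@H]2OC(C)(C)O[C@@H]2[C@@]1(C)OCOC | intermediate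
26 | 8,9,10-triol of 25 | O=C1/C=C(OCC)\C(C)=C/[C@@H]3OC(=O)C(=C)[C@@H]3[C@H](O)[C@H](O)[C@@]1(C)O | intermediate
27 | furanone 8,9-diol | O[C@H]1[C@H]2C(=C)C(=O)O[C@H]2/C=C(/C)C2=CC(=O)[C@](C)(O2)[C@H]1O | intermediate
28 | (4Z,6S,7S,8S,9S,10R)-9-hydroxy-8-(2-methylprop-2-enoyloxy)-1-oxo-3,10-epoxygermacra-2,4,11(13)-trien-12,6-olide | C=C(C)C(=O)O[C@H]1[C@H]2C(=C)C(=O)O[C@H]2/C=C(/C)C2=CC(=O)[C@](C)(O2)[C@H]1O | target

## Step count and least certain steps

Total steps: 19. Longest linear sequence: 19 (from 1; 13 and 15 are bought).

**Step 13 (key step, proposed new method).** The alkoxide may lose the acetylide by retro-addition, or the ynol ether may decompose before the shift, because an alkoxy-substituted alkyne has not been shown to take part in this rearrangement. Fallback with known chemistry, from 14 back to 18: ethynylmagnesium bromide with CeCl3 adds to 14 to give the 1α-ethynyl carbinol F1. Its potassium alkoxide, made with KH and 18-crown-6, undergoes the known all-carbon acetylenic anionic oxy-Cope expansion to the cyclodeca-2,5-dienone F2. Nucleophilic epoxidation of the enone with t-BuOOH and a base gives the 2,3-epoxy ketone F3. Isomerisation with Pd(PPh3)4 and 1,2-bis(diphenylphosphino)ethane gives the 1,3-diketone F4. O-Ethylation of the less hindered C3 oxygen with Et3OBF4 and a hindered amine returns to 18.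

**Step 16.** Epoxidation may occur from the other face, the backside closure may be slow because the ring must turn C11 behind C6, or the enol ether may capture the epoxide across the ring. Fallback, from 18 back to 25: dimethyldioxirane on 18 gives the 5,6-epoxide F5. DBU opens it by vinylogous elimination through C4 to the Z-dienone 6R-alcohol F6, in which the epoxide oxygen is kept on C6. This alcohol is oxidised with MnO2 to the 6-ketone F7, and Luche reduction from the open face gives the 6S alcohol F8. Should the epoxidation of 18 take the other face, the elimination gives the 6S alcohol F8 directly and these two operations are left out. Desilylation gives the 6,12-diol F9, and TEMPO with PhI(OAc)2 closes the lactone oxidatively with retention at C6 to give 25.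

**Step 11.** The hindered enolate may couple slowly, the product may be alkenylated twice, or the β,γ-alkene may move into conjugation. Fallback, from 12 back to 14: alkylation of the lithium enolate of 12 with allyl bromide gives the 6α-allyl ketone F10, trans to the C7 branch. The catalyst formed from Pd(dba)2, P(t-Bu)3 and isobutyryl chloride then moves the terminal alkene by one position to the (E)-propenyl group of 14.

**Step 2.** Displacement at a carbinol next to a ketone and a branched carbon may be slow, and elimination towards the dienone or epimerisation may take over. Fallback, from 2 back to 3: mesylation of 2 gives the α-mesyloxy ketone F11, and displacement with cesium 4-nitrobenzoate and 18-crown-6 in toluene, an SN2 reaction accelerated by the adjacent carbonyl, gives 3 with inversion.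

**Step 19.** Acylation may be unselective between O8 and O9, or the acyl group may migrate to O9. Fallback, from 27 back to 28: Bu2SnO converts the diol into the 8,9-O-dibutylstannylene acetal F12, which is acylated with methacryloyl chloride at low temperature at the more accessible oxygen, O8, without free base, to give 28.

## Further compounds

F1 | step 13 | 1α-ethynyl 1β-carbinol from 14 | C#C[C@]1(O)[C@](C)(OCOC)[C@H]2OC(C)(C)O[C@H]2[C@@H](C(=C)CO[Si](C)(C)C(C)(C)C)[C@@H]1/C=C/C
F2 | step 13 | (2Z,5Z)-cyclodeca-2,5-dien-1-one without the C3 oxygen | O=C1/C=C\[C@H](C)/C=C\[C@H](C(=C)CO[Si](C)(C)C(C)(C)C)[C@@H]2OC(C)(C)O[C@@H]2[C@@]1(C)OCOC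
F3 | step 13 | 2,3-epoxy ketone (epoxide configuration not controlled) | O=C1C3OC3[C@H](C)/C=C\[C@H](C(=C)CO[Si](C)(C)C(C)(C)C)[C@@H]2OC(C)(C)O[C@@H]2[C@@]1(C)OCOC
F4 | step 13 | cyclodec-5-ene-1,3-dione | O=C1CC(=O)[C@H](C)/C=C\[C@H](C(=C)CO[Si](C)(C)C(C)(C)C)[C@@H]2OC(C)(C)O[C@@H]2[C@@]1(C)OCOC
F5 | step 16 | 5,6-epoxide of 18 | O=C1/C=C(OCC)\[C@H](C)[C@H]3O[C@H]3[C@H](C(=C)CO[Si](C)(C)C(C)(C)C)[C@@H]2OC(C)(C)O[C@@H]2[C@@]1(C)OCOC
F6 | step 16 | (2E,4Z)-dienone (6R)-alcohol, 12-O-silyl | O=C1/C=C(OCC)\C(C)=C/[C@@H](O)[C@H](C(=C)CO[Si](C)(C)C(C)(C)C)[C@@H]2OC(C)(C)O[C@@H]2[C@@]1(C)OCOC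
F7 | step 16 | (2E,4Z)-dienone 6-ketone, 12-O-silyl | O=C1/C=C(OCC)\C(C)=C/C(=O)[C@H](C(=C)CO[Si](C)(C)C(C)(C)C)[C@@H]2OC(C)(C)O[C@@H]2[C@@]1(C)OCOC
F8 | step 16 | (2E,4Z)-dienone (6S)-alcohol, 12-O-silyl | O=C1/C=C(OCC)\C(C)=C/[C@H](O)[C@H](C(=C)CO[Si](C)(C)C(C)(C)C)[C@@H]2OC(C)(C)O[C@@H]2[C@@]1(C)OCOC
F9 | step 16 | (2E,4Z)-dienone (6S)-6,12-diol | O=C1/C=C(OCC)\C(C)=C/[C@H](O)[C@H](C(=C)CO)[C@@H]2OC(C)(C)O[C@@H]2[C@@]1(C)OCOC
F10 | step 11 | 6α-allyl ketone | O=C1[C@](C)(OCOC)[C@H]2OC(C)(C)O[C@H]2[C@@H](C(=C)CO[Si](C)(C)C(C)(C)C)[C@@H]1CC=C
F11 | step 2 | 8α-mesylate of 2 | C1=C(C)C(=O)[C@H](OS(C)(=O)=O)[C@@H](C(C)=C)C1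
F12 | step 19 | 8,9-O-dibutylstannylene acetal of 27 | CCCC[Sn]4(CCCC)O[C@H]1[C@H]2C(=C)C(=O)O[C@H]2/C=C(/C)C2=CC(=O)[C@](C)(O2)[C@H]1O4
A1 | alternative 1 | ten-membered Z-8,9-alkene triene core | C/C1=C/[C@@H]2OC(=O)C(=C)[C@@H]2/C=C\[C@@]2(C)OC1=CC2=O
A2 | alternative 2 | tricyclic alkoxycyclobutene photoadduct | C[C@]12OC3=C(C)[C@H]([C@H]3C1=O)[C@@H]4OC(=O)[C@H](CO[Si](C)(C)C(C)(C)C)[C@@H]4[C@@H]5OC(C)(C)O[C@H]25
A3 | alternative 3 | cis-fused methylene lactol ethyl acetal with C8 alkoxyamine | CC[Si](CC)(CC)O[C@H]1[C@@H](ON2C(C)(C)CCCC2(C)C)[C@H]3C(=C)[C@@H](OCC)O[C@H]3/C=C(/C)C2=CC(=O)[C@]1(C)O2
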